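**Plan**
1. Late cuts: the C5–C(=O) bond (methoxycarbonylation of a C5 bromide), the phenol O–H (carried as a mesylate) and the C9 alcohol (from a C9 methyl ester).
2. Key cut: the C3–C3a bond. The unit O1–C2(aryl)–C3(C9)–C3a of the dihydrofuran ring is a flavanone O1–C2(aryl)–C3–C4(=O)–C4a in disguise. Shifting the benzo carbon from the carbonyl carbon to C3 contracts the pyranone ring and leaves the old carbonyl carbon outside the ring as C9.
3. The flavanone is cut at C2–aryl (asymmetric conjugate addition of an arylboronic acid to a chromone). The chromone comes from a brominated 2-hydroxyacetophenone and a one-carbon amide acetal.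
4. Forward order: pyranone ring of the chromone, then the 2-aryl group, then contraction of the six-membered to the five-membered oxygen ring, then the three end-game adjustments.
5. Stereochemistry: C2 (S, as in natural flavanones) is set by a chiral pyridine-oxazoline palladium catalyst. C3 is set in the ring contraction under control of C2 (2,3-trans).

Key step: step 6

Assumption: the sense of induction of the palladium pyridine-oxazoline catalyst on chromones is taken to parallel that on 3-substituted cyclohexenones, so the (R)-ligand should give the (2S)-flavanone; if the first run shows the opposite sense, the (S)-ligand is used instead.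

**Step 1**
Reactants: 1 1-(2-hydroxy-3-methoxyphenyl)ethanone
Product: 2 1-(5-bromo-2-hydroxy-3-methoxyphenyl)ethanone
Conditions: NBS (1.05 equiv), MeCN, 0 °C to rt
Reagents that add atoms: N-bromosuccinimide, O=C1CCC(=O)N1Br
Why: Electrophilic aromatic bromination goes to C5, the only open position ortho or para to the strongly activating hydroxyl group, which is also meta to the acetyl group.

**Step 2**
Reactants: 2 1-(5-bromo-2-hydroxy-3-methoxyphenyl)ethanone; 3 N,N-dimethylformamide dimethyl acetal
Product: 5 6-bromo-8-methoxy-4H-chromen-4-one, via enaminone 4 (not isolated)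
Conditions: 3 (1.5 equiv), toluene, 100 °C; evaporate; conc. HCl, CH2Cl2, 40 °C
Reagents that add atoms: N,N-dimethylformamide dimethyl acetal (compound 3), COC(OC)N(C)C
Why: The methyl ketone condenses with the amide acetal to enaminone 4, and acid then drives conjugate addition of the phenol oxygen to the enaminone β-carbon with loss of dimethylamine (the standard enaminone route to chromones), which closes the pyranone ring.

**Step 3**
Reactants: 6 2-methoxy-4-(4,4,5,5-tetramethyl-1,3,2-dioxaborolan-2-yl)phenol
Product: 7 2-methoxy-4-(4,4,5,5-tetramethyl-1,3,2-dioxaborolan-2-yl)phenyl methanesulfonate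
Conditions: MsCl, Et3N, CH2Cl2, 0 °C
Reagents that add atoms: methanesulfonyl chloride, CS(=O)(=O)Cl
Why: Sulfonylation of the phenol under amine base should be clean because the pinacol boronate is inert to MsCl and Et3N.

**Step 4**
Reactants: 7 2-methoxy-4-(4,4,5,5-tetramethyl-1,3,2-dioxaborolan-2-yl)phenyl methanesulfonate
Product: 8 [3-methoxy-4-(methylsulfonyloxy)phenyl]boronic acid
Conditions: NaIO4, NH4OAc, acetone/H2O, rt
Reagents that add atoms: water, O
Why: Periodate cleaves the pinacol released in the hydrolysis equilibrium of the boronate to acetone, which drives the ester to the free boronic acid needed for transmetalation in step 5, and the mesylate is stable to these buffered conditions.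

**Step 5**
Reactants: 5 6-bromo-8-methoxy-4H-chromen-4-one; 8 [3-methoxy-4-(methylsulfonyloxy)phenyl]boronic acid (2.5 equiv)
Product: 9 (2S)-6-bromo-8-methoxy-2-[3-methoxy-4-(methylsulfonyloxy)phenyl]-2,3-dihydro-4H-chromen-4-one
Conditions: Pd(OCOCF3)2 (5 mol %), (R)-4-tert-butyl-2-(pyridin-2-yl)-4,5-dihydrooxazole (6 mol %), NH4PF6 (30 mol %), H2O (5 equiv), ClCH2CH2Cl, 60 °C
Reagents that add atoms: none
Why: In this palladium-catalysed asymmetric conjugate addition of an arylboronic acid to a chromone, the cationic aryl-palladium species formed by transmetalation inserts the C2=C3 bond on the face left open by the tert-butyl group of the pyridine-oxazoline ligand, which sets C2 as S, and protonolysis of the palladium enolate releases the flavanone while the metal stays divalent, so the C–Br bond and the mesylate are not touched.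

**Step 6**
Reactants: 9 (2S)-6-bromo-8-methoxy-2-[3-methoxy-4-(methylsulfonyloxy)phenyl]-2,3-dihydro-4H-chromen-4-one
Product: 12 methyl (2S,3S)-5-bromo-7-methoxy-2-[3-methoxy-4-(methylsulfonyloxy)phenyl]-2,3-dihydro-1-benzofuran-3-carboxylate (2,3-trans), via methyl enol ether 10 (not isolated), via iodanyl ketal 11 (not isolated)
Conditions: HC(OMe)3, conc. H2SO4, rt; then PhI(OAc)2 (1.3 equiv), rt to 40 °C; aq. NaHCO3
Reagents that add atoms: trimethyl orthoformate, COC(OC)OC
Why: Acid and orthoformate turn the ketone into methyl enol ether 10, whose C3 attacks the electrophilic trivalent iodine of PhI(OAc)2 on the face opposite the pseudo-equatorial 2-aryl group while methanol caps C4, giving iodanyl ketal 11 with iodine equatorial. In that geometry the C4–C4a bond lies antiperiplanar to the C3–I bond, so the benzo carbon C4a shifts from C4 to C3 as iodobenzene leaves, and the dimethoxycarbenium ion left at C4 collapses to the methyl ester on work-up. This is the known hypervalent-iodine oxidative ring contraction of flavanones to methyl trans-2-aryl-2,3-dihydrobenzofuran-3-carboxylates, a relative of the oxidative 1,2-aryl shift of aryl ketones to arylacetates. The dihydrofuran ring is closed not by a cyclisation but by contraction of the pyranone through a 1,2-aryl shift via a bridged phenonium-type transition state, the C3–C3a bond forming as C4 is pushed out of the ring. The new C3 centre is controlled by the resident (2S) centre, because anti delivery of iodine followed by inversion at C3 places the ester trans to the aryl group, i.e. (2S,3S). The step needs benzo-carbon migration to win over 2-aryl migration (isoflavone) and over dehydrogenation (flavone); the equatorial iodine, the electron-poor mesylated 2-aryl group and the O1-activated migrating carbon C4a should secure this.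

**Step 7**
Reactants: 12 methyl (2S,3S)-5-bromo-7-methoxy-2-[3-methoxy-4-(methylsulfonyloxy)phenyl]-2,3-dihydro-1-benzofuran-3-carboxylate
Product: 13 4-[(2S,3R)-5-bromo-3-(hydroxymethyl)-7-methoxy-2,3-dihydro-1-benzofuran-2-yl]-2-methoxyphenyl methanesulfonate
Conditions: iBu2AlH (DIBAL-H, 3 equiv), CH2Cl2, −78 to 0 °C; aq. potassium sodium tartrate (KNaC4H4O6)
Reagents that add atoms: none
Why: Hydride reduction of the ester to the primary alcohol by DIBAL-H is fast at low temperature and is not basic, so the β-aryloxy ester is not opened by elimination of the O1 phenoxide and C3 is not epimerised, while the aryl bromide and aryl mesylate are inert to this reagent (the C3 descriptor changes from S to R by priority only).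

**Step 8**
Reactants: 13 4-[(2S,3R)-5-bromo-3-(hydroxymethyl)-7-methoxy-2,3-dihydro-1-benzofuran-2-yl]-2-methoxyphenyl methanesulfonate
Product: 14 4-[(2S,3R)-5-bromo-3-(hydroxymethyl)-7-methoxy-2,3-dihydro-1-benzofuran-2-yl]-2-methoxyphenol
Conditions: KOH, MeOH/THF/H2O, 50 °C, argon; then aq. NH4Cl
Reagents that add atoms: none
Why: Alkaline hydrolysis of the aryl methanesulfonate (attack of hydroxide at sulfur or sulfene elimination) frees the phenol at a stage where no ester is present and C3–H is no longer acidified, so neither saponification nor β-elimination of O1 can interfere and both stereocentres stay as they are.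

**Step 9**
Reactants: 14 4-[(2S,3R)-5-bromo-3-(hydroxymethyl)-7-methoxy-2,3-dihydro-1-benzofuran-2-yl]-2-methoxyphenol
Product: 15 curlignan, methyl (2S,3R)-2-(4-hydroxy-3-methoxyphenyl)-3-(hydroxymethyl)-7-methoxy-2,3-dihydro-1-benzofuran-5-carboxylate
Conditions: Pd(OAc)2 (5 mol %), Xantphos (6 mol %), CO (1 atm), Et3N, MeOH/DMF, 70 °C
Reagents that add atoms: carbon monoxide, [C-]#[O+]; methanol, CO
Why: In this palladium-catalysed alkoxycarbonylation (Heck carbonylation) of the aryl bromide, oxidative addition of zerovalent palladium at C5–Br, CO insertion and methanolysis of the acyl-palladium species give the methyl ester, with the free phenol and primary alcohol outcompeted by the large excess of methanol and no stereocentre involved.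

**Compound list**
1 | 1-(2-hydroxy-3-methoxyphenyl)ethanone | CC(=O)c1cccc(OC)c1O | starting material
2 | 1-(5-bromo-2-hydroxy-3-methoxyphenyl)ethanone | CC(=O)c1cc(Br)cc(OC)c1O | intermediate
3 | N,N-dimethylformamide dimethyl acetal | COC(OC)N(C)C | starting material
4 | (E)-1-(5-bromo-2-hydroxy-3-methoxyphenyl)-3-(dimethylamino)prop-2-en-1-one | CN(C)/C=C/C(=O)c1cc(Br)cc(OC)c1O | intermediate (not isolated)
5 | 6-bromo-8-methoxy-4H-chromen-4-one | O=c1ccoc2c(OC)cc(Br)cc12 | intermediate
6 | 2-methoxy-4-(4,4,5,5-tetramethyl-1,3,2-dioxaborolan-2-yl)phenol | COc1cc(ccc1O)B1OC(C)(C)C(C)(C)O1 | starting material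
7 | 2-methoxy-4-(4,4,5,5-tetramethyl-1,3,2-dioxaborolan-2-yl)phenyl methanesulfonate | COc1cc(ccc1OS(C)(=O)=O)B1OC(C)(C)C(C)(C)O1 | intermediate
8 | [3-methoxy-4-(methylsulfonyloxy)phenyl]boronic acid | COc1cc(ccc1OS(C)(=O)=O)B(O)O | intermediate
9 | (2S)-6-bromo-8-methoxy-2-[3-methoxy-4-(methylsulfonyloxy)phenyl]-2,3-dihydro-4H-chromen-4-one | O=C1C[C@@H](c2ccc(OS(C)(=O)=O)c(OC)c2)Oc2c1cc(Br)cc2OC | intermediate
10 | (2S)-6-bromo-4,8-dimethoxy-2-[3-methoxy-4-(methylsulfonyloxy)phenyl]-2H-chromene | COC1=C[C@@H](c2ccc(OS(C)(=O)=O)c(OC)c2)Oc2c1cc(Br)cc2OC | intermediate (not isolated)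
11 | (2R,3R)-3-[acetoxy(phenyl)-λ3-iodanyl]-6-bromo-4,4,8-trimethoxy-2-[3-methoxy-4-(methylsulfonyloxy)phenyl]chromane (iodine trans to the aryl group; same spatial arrangement at C2 as in 9) | COC1(OC)[C@H](I(OC(C)=O)c2ccccc2)[C@@H](c2ccc(OS(C)(=O)=O)c(OC)c2)Oc2c1cc(Br)cc2OC | intermediate (not isolated)
12 | methyl (2S,3S)-5-bromo-7-methoxy-2-[3-methoxy-4-(methylsulfonyloxy)phenyl]-2,3-dihydro-1-benzofuran-3-carboxylate (2,3-trans) | Brc1cc(OC)c2c(c1)[C@H](C(=O)OC)[C@@H](c1ccc(OS(C)(=O)=O)c(OC)c1)O2 | intermediate
13 | 4-[(2S,3R)-5-bromo-3-(hydroxymethyl)-7-methoxy-2,3-dihydro-1-benzofuran-2-yl]-2-methoxyphenyl methanesulfonate | Brc1cc(OC)c2c(c1)[C@H](CO)[C@@H](c1ccc(OS(C)(=O)=O)c(OC)c1)O2 | intermediate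
14 | 4-[(2S,3R)-5-bromo-3-(hydroxymethyl)-7-methoxy-2,3-dihydro-1-benzofuran-2-yl]-2-methoxyphenol | Brc1cc(OC)c2c(c1)[C@H](CO)[C@@H](c1ccc(O)c(OC)c1)O2 | intermediate
15 | curlignan, methyl (2S,3R)-2-(4-hydroxy-3-methoxyphenyl)-3-(hydroxymethyl)-7-methoxy-2,3-dihydro-1-benzofuran-5-carboxylate | COC(=O)c1cc(OC)c2c(c1)[C@H](CO)[C@@H](c1ccc(O)c(OC)c1)O2 | target

**Step count and risks**
Total steps: 9. Longest linear sequence: 7 steps (steps 1, 2, 5, 6, 7, 8, 9 from compound 1; the sequence 3, 4, 5, 6, 7, 8, 9 from compound 6 is equally long).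

Steps most likely to fail:

Step 6. The 2-aryl group may migrate instead of the benzo carbon, or the enol ether may simply be dehydrogenated. Migration may also be slow because the bromide meta to C4a makes ring A less electron-rich, and acid-induced opening and reclosure of the pyranone before oxidation could erode the C2 configuration. The fallback sets out from 9 and returns at 12, and makes the same C4a shift from C4 to C3 through a carbene instead of an iodane. Compound 9 is condensed with acetal 3 in hot toluene to the enaminone (2R,3E)-6-bromo-3-[(dimethylamino)methylidene]-8-methoxy-2-[3-methoxy-4-(methylsulfonyloxy)phenyl]-2,3-dihydro-4H-chromen-4-one F1 (E geometry expected; the C2 descriptor changes by priority only). Diazo transfer with methanesulfonyl azide in MeCN then gives the diazoketone (2R)-6-bromo-3-diazo-8-methoxy-2-[3-methoxy-4-(methylsulfonyloxy)phenyl]-2,3-dihydro-4H-chromen-4-one F2. Photochemical Wolff rearrangement of this s-cis-locked diazoketone (365 nm, MeOH/THF) should give the ring-contracted ketene, which methanol traps as ester 12 together with its cis epimer methyl (2S,3R)-5-bromo-7-methoxy-2-[3-methoxy-4-(methylsulfonyloxy)phenyl]-2,3-dihydro-1-benzofuran-3-carboxylate F3. Brief treatment with catalytic DBU in CH2Cl2 equilibrates F3 to the trans ester 12. No 2-aryl shift can compete in this sequence, since only the substituent on the carbonyl carbon migrates.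

Step 5. Insertion of the electron-rich, bromine-bearing chromone into the aryl-palladium bond may be slower than protodeboronation or homocoupling of 8. Facial discrimination may be insufficient, and adventitious zerovalent palladium may insert into the C–Br bond. The fallback sets out from 2 and returns at 9, and builds the C2–O1 bond instead of the C2–aryl bond. Vanillin is mesylated (MsCl, Et3N) to 4-formyl-2-methoxyphenyl methanesulfonate F4. Acid-mediated Claisen–Schmidt condensation with 2 (SOCl2 in EtOH, HCl formed in situ) gives the chalcone (E)-1-(5-bromo-2-hydroxy-3-methoxyphenyl)-3-[3-methoxy-4-(methylsulfonyloxy)phenyl]prop-2-en-1-one F5. NaOAc in refluxing EtOH closes it by oxa-Michael addition to the racemic flavanone 6-bromo-8-methoxy-2-[3-methoxy-4-(methylsulfonyloxy)phenyl]-2,3-dihydro-4H-chromen-4-one F6. Kinetic resolution by asymmetric transfer hydrogenation with RuCl(p-cymene)[(R,R)-TsDPEN] and HCO2H/Et3N in EtOAc follows. By the usual model for aryl ketones this catalyst delivers hydride to give the (4R)-alcohol, so it should consume the (2R)-ketone as the cis-alcohol 4-[(2R,4R)-6-bromo-4-hydroxy-8-methoxy-3,4-dihydro-2H-chromen-2-yl]-2-methoxyphenyl methanesulfonate F7 and leave (2S)-ketone 9, which is separated by chromatography.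

Step 8. Once the 4-hydroxyphenyl group is ionised in warm alkali, the dihydrofuran ring may open through a quinone methide, leading to C2 epimerisation or loss of the C9 unit as formaldehyde; under milder conditions the sulfonate may cleave incompletely. The fallback sets out from 13 and returns at 15, reversing the order and removing the mesylate cold. Methoxycarbonylation of 13 (Pd(OAc)2, Xantphos, CO, Et3N, MeOH/DMF, 70 °C) gives methyl (2S,3R)-3-(hydroxymethyl)-7-methoxy-2-[3-methoxy-4-(methylsulfonyloxy)phenyl]-2,3-dihydro-1-benzofuran-5-carboxylate F8. The mesylate is then removed with LiN(iPr)2 (3.5 equiv, THF, −78 °C) by deprotonation of the sulfonyl methyl group and sulfene elimination. The ester has no α-hydrogen and is tolerated, and the phenoxide is quenched cold with aq. NH4Cl to give 15.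

**Further compounds**
F1 | step 6 | (2R,3E)-6-bromo-3-[(dimethylamino)methylidene]-8-methoxy-2-[3-methoxy-4-(methylsulfonyloxy)phenyl]-2,3-dihydro-4H-chromen-4-one | CN(C)/C=C1/C(=O)c2cc(Br)cc(OC)c2O[C@@H]1c1ccc(OS(C)(=O)=O)c(OC)c1
F2 | step 6 | (2R)-6-bromo-3-diazo-8-methoxy-2-[3-methoxy-4-(methylsulfonyloxy)phenyl]-2,3-dihydro-4H-chromen-4-one | [N-]=[N+]=C1C(=O)c2cc(Br)cc(OC)c2O[C@@H]1c1ccc(OS(C)(=O)=O)c(OC)c1
F3 | step 6 | methyl (2S,3R)-5-bromo-7-methoxy-2-[3-methoxy-4-(methylsulfonyloxy)phenyl]-2,3-dihydro-1-benzofuran-3-carboxylate (2,3-cis) | Brc1cc(OC)c2c(c1)[C@@H](C(=O)OC)[C@@H](c1ccc(OS(C)(=O)=O)c(OC)c1)O2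
F4 | step 5 | 4-formyl-2-methoxyphenyl methanesulfonate | COc1cc(C=O)ccc1OS(C)(=O)=O
F5 | step 5 | (E)-1-(5-bromo-2-hydroxy-3-methoxyphenyl)-3-[3-methoxy-4-(methylsulfonyloxy)phenyl]prop-2-en-1-one | COc1cc(/C=C/C(=O)c2cc(Br)cc(OC)c2O)ccc1OS(C)(=O)=O
F6 | step 5 | racemic 6-bromo-8-methoxy-2-[3-methoxy-4-(methylsulfonyloxy)phenyl]-2,3-dihydro-4H-chromen-4-one | O=C1CC(c2ccc(OS(C)(=O)=O)c(OC)c2)Oc2c1cc(Br)cc2OC
F7 | step 5 | 4-[(2R,4R)-6-bromo-4-hydroxy-8-methoxy-3,4-dihydro-2H-chromen-2-yl]-2-methoxyphenyl methanesulfonate | O[C@@H]1C[C@H](c2ccc(OS(C)(=O)=O)c(OC)c2)Oc2c1cc(Br)cc2OC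
F8 | step 8 | methyl (2S,3R)-3-(hydroxymethyl)-7-methoxy-2-[3-methoxy-4-(methylsulfonyloxy)phenyl]-2,3-dihydro-1-benzofuran-5-carboxylate | COC(=O)c1cc(OC)c2c(c1)[C@H](CO)[C@@H](c1ccc(OS(C)(=O)=O)c(OC)c1)O2
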